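## The problem

The target is a 1,4-bis(indol-3-yl)-2,3,5,6-tetramethoxybenzene. Numbering the central benzene C-1 to C-6, methoxy groups sit on C-1, C-2, C-4 and C-5, the 5-hydroxyindol-3-yl group (indole A) on C-3 and the 6-prenylindol-3-yl group (indole B) on C-6. There is no stereocentre; the difficulty is regiochemical and steric. The central ring is hexasubstituted, each aryl–indole bond is flanked by two methoxy groups, and the two indoles differ only in remote substituents. Any symmetric central building block therefore offers two identical sites to two almost identical partners. The prenyl alkene rules out strong acid, electrophilic halogen (once it is present) and hydrogenolysis. The phenol of indole A must stay distinct from four aryl methyl ethers, so it cannot be freed by a late demethylation, and the 5-hydroxyindole and any free hydroquinone are easily oxidized. The feature that makes the key step possible is the para pair of oxygenated carbons C-2 and C-5: with C-6 (aryl) and C-1 (OMe) between them they form a four-carbon unit O–C, C–aryl, C–OMe, C–O, which is the carbon skeleton of a 3-aryl-4-methoxycyclobutene-1,2-dione (from squaric ester). The remaining carbons C-3 (aryl) and C-4 (OMe) are an α-aryl enol ether, so a 4-alkenyl-4-hydroxycyclobutenone built from these two pieces is an isomer of the fully substituted hydroquinone.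

## Retrosynthesis

**20 to 19.** The last operation cuts no skeletal bond: two N–S bonds and one O–Si bond are cleaved in 19. Tosyl on both indole nitrogens makes each indol-3-yl group behave as an ordinary aryl group, which the regiochemistry of steps 7 and 8 depends on. The triisopropylsilyl ether keeps the phenol apart from the methyl ethers and survives organolithium chemistry. All three groups should fall to fluoride, which touches neither the prenyl group nor the methyl ethers; a benzyl ether is excluded because of the prenyl alkene.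

**19 to 18.** The O–CH3 bonds at C-2 and C-5 are cut, giving hydroquinone 18. Two of the four methoxy groups are thus carried through the ring construction; only two ordinary phenol alkylations are asked of the forward step.

**18 to 16 (key disconnection).** The ring bond C-4–C-5 is cut and C-2 is joined to C-5 instead, which turns the arene into the 4-alkenyl-4-hydroxycyclobutenone 16. Cutting here instead of at the two aryl–indole bonds removes the symmetry problem, because the two indoles now sit on different, non-equivalent precursors. It also removes the steric problem, because the crowded ring is formed by an intramolecular pericyclic cascade (through dienylketene 17) and not by intermolecular coupling at a di-ortho-substituted position. Compound 16 contains no benzene ring at the centre and is one C–C bond away from two simple halves. The forward reaction must open the four-membered ring with the hydroxyl rotating outward and close the six-membered ring.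

**16 to 8 and 14.** The bond C-2–C-3 (carbinol carbon to the aryl-bearing vinyl carbon) is cut, leading to cyclobutenedione 8 and the α-aryl-β-methoxyvinyllithium 15, made from bromide 14. The forward addition must take place at the carbonyl of 8 next to the methoxy-bearing carbon. That carbonyl is the free ketone; the other is deactivated as a vinylogous ester, and the N-tosyl group keeps the indole from competing as a donor.

**8 to 4 and 5.** The bond between the squarate carbon and C-3 of indole B is cut. Dimethyl squarate 5 takes up the indol-3-ylmagnesium reagent 6 (from iodide 4), and the adduct 7 collapses to 8. An acid-releasing Friedel–Crafts reaction with squaric dichloride was set aside because of the prenyl group.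

**4 to 2 to 1.** Iodide 4 comes from 6-prenylindole 2 by C-3 iodination (via 3) and N-sulfonylation. The prenyl C–C bond of 2 is cut back to commercial 6-bromoindole 1 (Stille coupling). Iodine and not bromine is used at C-3 because it does not add to the prenyl alkene.

**14 to 12 to 11 to 10 to 9.** Bromide 14 is the product of bromine addition to enol ether 12 (dibromide 13) and loss of HBr. Enol ether 12 is the Wittig product of aldehyde 11, which is commercial 5-hydroxyindole-3-carbaldehyde 9 after O-silylation (10) and N-tosylation. Indole A is placed in this half because the sequence uses bromine, which indole B with its prenyl group would not survive.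

## Roads not taken

**Alternative 1:** Cut both aryl–indole bonds. The forward key step would be two successive Suzuki–Miyaura couplings of 1,4-dibromo-2,3,5,6-tetramethoxybenzene A1, first with boronate A2 to give bromide A3, then with boronate A4. Its redox twin is acid-promoted addition of the free indoles to 2,5-dichloro-1,4-benzoquinone A5. This is the obvious route. Its weaknesses are structural:
- A1 and A5 each have two identical reactive sites, so the first coupling is statistical.
- Every C–Br bond of A1 and A3 is flanked by two methoxy groups, while A2 and A4 are protodeboronation-prone heteroaryl boronates.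
- The quinone variant needs acid and an oxidant in the presence of the prenyl group and an oxidizable 5-oxygenated indole, then chloride-to-methoxide exchange and a reductive tetramethylation.

The chosen plan has no statistical step and forms the crowded ring intramolecularly.

**Alternative 2:** Cut the central ring into two C3 units, as in the biosynthesis. The forward key step would be a head-to-tail double Claisen condensation of the two indol-3-ylpyruvates A6 and A7 to the dihydroxyquinone A8. The two esters are chemically equivalent, so the cross product is accompanied by both homodimers. Arylpyruvates also react as ketones (aldol) more readily than as esters (Claisen). Finally A8 must be reduced and alkylated four times on oxygen beside two free indole N–H groups. The chosen plan decides which indole goes where by the order of two polar additions and arrives with two of the four methyl ethers already in place.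

**Alternative 3:** Cut three ring bonds in a Dötz benzannulation of the zerovalent chromium carbene complex A9, (CO)5Cr=C(OMe)C(OMe)=CH–aryl, with ynol ether A10 and carbon monoxide. Here the regiochemistry rests on the direction of alkyne insertion. The target needs the indolyl group of A10 to end up remote from the new phenol carbon, against the usual steric preference, and heteroatom-substituted alkynes often insert differently again. A9 also needs stoichiometric chromium and several steps of its own. In the chosen plan every ring substituent is fixed by σ bonds made before the pericyclic step.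

Key step: step 9

Abbreviations: Ts = 4-methylbenzenesulfonyl; TIPS = tri(propan-2-yl)silyl; prenyl = 3-methylbut-2-en-1-yl.

Assumption: the enol ether double bond of 12 to 17 is expected as an E/Z mixture and is written without geometry, and carbinol 16 is racemic; both features disappear when the arene forms, and the target has no stereocentre.

## Steps

**Step 1**
Reactants: 1 6-bromo-1H-indole
Product: 2 6-prenyl-1H-indole
Conditions: tributyl(prenyl)stannane, Pd(PPh3)4 (5 mol %), DMF, 100 °C
Reagents that add atoms: tributyl(3-methylbut-2-en-1-yl)stannane, CCCC[Sn](CCCC)(CCCC)CC=C(C)C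
Why: Stille coupling of an aryl bromide with an allylic stannane under the zerovalent palladium complex Pd(PPh3)4; the free N–H is tolerated and reductive elimination at the less hindered allyl terminus should favour the linear prenyl isomer.

**Step 2**
Reactants: 2 6-prenyl-1H-indole
Product: 4 3-iodo-6-prenyl-1-Ts-1H-indole, via 3-iodo-6-prenyl-1H-indole 3 (not isolated)
Conditions: I2, KOH, DMF, 0 °C; then TsCl, 0 °C to rt
Reagents that add atoms: iodine, II; 4-methylbenzenesulfonyl chloride, Cc1ccc(S(=O)(=O)Cl)cc1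
Why: Electrophilic iodination of the indolide at C-3 is much faster than any reaction of iodine with the trisubstituted alkene, and N-sulfonylation in the same flask avoids isolating the labile N–H iodide.

**Step 3**
Reactants: 4 3-iodo-6-prenyl-1-Ts-1H-indole; 5 3,4-dimethoxycyclobut-3-ene-1,2-dione (dimethyl squarate)
Product: 8 3-methoxy-4-(6-prenyl-1-Ts-1H-indol-3-yl)cyclobut-3-ene-1,2-dione, via indol-3-ylmagnesium chloride 6 (not isolated), via chloromagnesium alkoxide adduct 7 (not isolated)
Conditions: i-PrMgCl·LiCl, THF, −40 °C; then 5, −78 to −40 °C; then (CF3CO)2O, −78 to 0 °C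
Reagents that add atoms: none
Why: Iodine–magnesium exchange gives a 3-magnesio-1-sulfonylindole that does not migrate to C-2; 1,2-addition to a squarate carbonyl and trifluoroacetylation, ionization and loss of one methyl group from the adduct is the standard route to 3-aryl-4-alkoxycyclobutenediones.

**Step 4**
Reactants: 9 5-hydroxy-1H-indole-3-carbaldehyde
Product: 10 5-(TIPS-oxy)-1H-indole-3-carbaldehyde
Conditions: TIPSCl, imidazole, DMF, rt
Reagents that add atoms: chlorotri(propan-2-yl)silane, CC(C)[Si](Cl)(C(C)C)C(C)C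
Why: Phenol silylation; under imidazole conditions the weakly nucleophilic N–H of a 3-formylindole is not silylated.

**Step 5**
Reactants: 10 5-(TIPS-oxy)-1H-indole-3-carbaldehyde
Product: 11 1-Ts-5-(TIPS-oxy)-1H-indole-3-carbaldehyde
Conditions: TsCl, Et3N, DMAP (cat.), CH2Cl2, rt
Reagents that add atoms: 4-methylbenzenesulfonyl chloride, Cc1ccc(S(=O)(=O)Cl)cc1
Why: N-sulfonylation of the acidic N–H of a 3-acylindole; the tosyl group later keeps bromine and tert-butyllithium away from the indole ring.

**Step 6**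
Reactants: 11 1-Ts-5-(TIPS-oxy)-1H-indole-3-carbaldehyde
Product: 12 3-(2-methoxyethenyl)-1-Ts-5-(TIPS-oxy)-1H-indole
Conditions: Ph3P(CH2OMe)Cl, NaN(SiMe3)2, THF, 0 °C; then 11, 0 °C to rt
Reagents that add atoms: (methoxymethyl)triphenylphosphonium chloride, COC[P+](c1ccccc1)(c1ccccc1)c1ccccc1.[Cl-]
Why: Wittig reaction with the methoxymethylene ylide; the E/Z mixture is used as such because the geometry is lost later.

**Step 7**
Reactants: 12 3-(2-methoxyethenyl)-1-Ts-5-(TIPS-oxy)-1H-indole
Product: 14 3-(1-bromo-2-methoxyethenyl)-1-Ts-5-(TIPS-oxy)-1H-indole, via vicinal dibromide 13 (not isolated)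
Conditions: Br2 (1.0 equiv), CH2Cl2, −78 °C; then DBU, −78 to 0 °C
Reagents that add atoms: bromine, BrBr
Why: Bromine adds to the enol ether far faster than to the deactivated N-sulfonylindole; in the dibromide the bromide on the methoxy-bearing carbon is the labile α-halo ether leaving group and the benzylic hydrogen is the acidic one, so HBr is lost towards the 1-bromo-2-methoxyalkene (bromination–dehydrobromination of an enol ether).

**Step 8**
Reactants: 14 3-(1-bromo-2-methoxyethenyl)-1-Ts-5-(TIPS-oxy)-1H-indole; 8 3-methoxy-4-(6-prenyl-1-Ts-1H-indol-3-yl)cyclobut-3-ene-1,2-dione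
Product: 16 4-hydroxy-3-methoxy-4-{2-methoxy-1-[1-Ts-5-(TIPS-oxy)-1H-indol-3-yl]ethenyl}-2-(6-prenyl-1-Ts-1H-indol-3-yl)cyclobut-2-en-1-one, via alkenyllithium 15 (not isolated)
Conditions: t-BuLi (2 equiv), THF, −78 °C; then added to 8, THF, −78 °C; aq. NH4Cl
Reagents that add atoms: none
Why: Bromine–lithium exchange on a β-alkoxyvinyl bromide followed by 1,2-addition of the alkenyllithium to the cyclobutenedione; attack goes to the carbonyl next to the methoxy-bearing carbon because the other carbonyl is a vinylogous ester and the N-tosylindole is only a weak donor. The new carbinol centre is formed racemic and is destroyed in step 9; 16 is a vinylogous hemiacetal and is taken on without acidic contact.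

**Step 9**
Reactants: 16 4-hydroxy-3-methoxy-4-{2-methoxy-1-[1-Ts-5-(TIPS-oxy)-1H-indol-3-yl]ethenyl}-2-(6-prenyl-1-Ts-1H-indol-3-yl)cyclobut-2-en-1-one
Product: 18 3,6-dimethoxy-2-(6-prenyl-1-Ts-1H-indol-3-yl)-5-[1-Ts-5-(TIPS-oxy)-1H-indol-3-yl]benzene-1,4-diol, via dienylketene 17 (not isolated)
Conditions: toluene (degassed), 110 °C, argon
Reagents that add atoms: none
Why: On heating, the cyclobutenone opens by conrotatory 4π electrocyclic cleavage of the C-1–C-4 bond to dienylketene 17. The hydroxyl on C-4, the donor, rotates outward, which turns the alkenyl group inward and places it cis to the ketene. A disrotatory 6π electrocyclization then closes the six-membered carbocycle by bonding the ketene carbon to the methoxy-bearing enol ether carbon, and tautomerization of the resulting cyclohexa-2,4-dienone gives hydroquinone 18. The closest known reaction type is the thermal ring expansion of 4-alkenyl-4-hydroxycyclobutenones to hydroquinones (Moore rearrangement family). No stereocentre is formed; the racemic carbinol centre and the enol ether geometry are both erased on aromatization. The only selectivity needed is the torquoselectivity of the opening, secured by the hydroxyl group; regiochemistry is not at stake because all six substituents already sit on the six carbons that become the ring, in the order fixed by the bonds made in steps 3 and 8. Degassed solvent and base-washed glass protect the electron-rich hydroquinone and the acid-labile carbinol.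

**Step 10**
Reactants: 18 3,6-dimethoxy-2-(6-prenyl-1-Ts-1H-indol-3-yl)-5-[1-Ts-5-(TIPS-oxy)-1H-indol-3-yl]benzene-1,4-diol
Product: 19 6-prenyl-1-Ts-3-{2,3,5,6-tetramethoxy-4-[1-Ts-5-(TIPS-oxy)-1H-indol-3-yl]phenyl}-1H-indole
Conditions: MeI, K2CO3, acetone, 45 °C, argon
Reagents that add atoms: iodomethane, CI
Why: Williamson O-methylation of both phenols; carbonate in acetone is mild enough that the hindered aryl triisopropylsilyl ether and the sulfonamides should stay intact, and argon keeps the hydroquinone dianion from oxidizing.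

**Step 11**
Reactants: 19 6-prenyl-1-Ts-3-{2,3,5,6-tetramethoxy-4-[1-Ts-5-(TIPS-oxy)-1H-indol-3-yl]phenyl}-1H-indole
Product: 20 3-{2,3,5,6-tetramethoxy-4-(6-prenyl-1H-indol-3-yl)phenyl}-1H-indol-5-ol (target)
Conditions: TBAF (excess), THF, 65 °C, argon; aq. NH4Cl
Reagents that add atoms: none
Why: Fluoride cleaves the aryl silyl ether at once and, at reflux, both indole N-sulfonyl groups (attack at sulfur, the indolide being a good leaving group); prenyl alkene and aryl methyl ethers are inert to fluoride.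

## Compound list

1 | 6-bromo-1H-indole | Brc1ccc2cc[nH]c2c1 | starting material
2 | 6-(3-methylbut-2-en-1-yl)-1H-indole | CC(C)=CCc1ccc2cc[nH]c2c1 | intermediate
3 | 3-iodo-6-(3-methylbut-2-en-1-yl)-1H-indole | CC(C)=CCc1ccc2c(I)c[nH]c2c1 | intermediate (not isolated)
4 | 3-iodo-6-(3-methylbut-2-en-1-yl)-1-(4-methylbenzenesulfonyl)-1H-indole | CC(C)=CCc1ccc2c(I)cn(S(=O)(=O)c3ccc(C)cc3)c2c1 | intermediate
5 | 3,4-dimethoxycyclobut-3-ene-1,2-dione (dimethyl squarate) | COC1=C(OC)C(=O)C1=O | starting material
6 | chloro[6-(3-methylbut-2-en-1-yl)-1-(4-methylbenzenesulfonyl)-1H-indol-3-yl]magnesium | Cl[Mg]c1cn(S(=O)(=O)c2ccc(C)cc2)c2cc(CC=C(C)C)ccc12 | intermediate (not isolated)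
7 | chloromagnesium 2,3-dimethoxy-1-[6-(3-methylbut-2-en-1-yl)-1-(4-methylbenzenesulfonyl)-1H-indol-3-yl]-4-oxocyclobut-2-en-1-olate | Cl[Mg]OC1(c2cn(S(=O)(=O)c3ccc(C)cc3)c3cc(CC=C(C)C)ccc23)C(OC)=C(OC)C1=O | intermediate (not isolated)
8 | 3-methoxy-4-[6-(3-methylbut-2-en-1-yl)-1-(4-methylbenzenesulfonyl)-1H-indol-3-yl]cyclobut-3-ene-1,2-dione | COC1=C(c2cn(S(=O)(=O)c3ccc(C)cc3)c3cc(CC=C(C)C)ccc23)C(=O)C1=O | intermediate
9 | 5-hydroxy-1H-indole-3-carbaldehyde | O=Cc1c[nH]c2ccc(O)cc12 | starting material
10 | 5-{[tri(propan-2-yl)silyl]oxy}-1H-indole-3-carbaldehyde | O=Cc1c[nH]c2ccc(O[Si](C(C)C)(C(C)C)C(C)C)cc12 | intermediate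
11 | 1-(4-methylbenzenesulfonyl)-5-{[tri(propan-2-yl)silyl]oxy}-1H-indole-3-carbaldehyde | O=Cc1cn(S(=O)(=O)c2ccc(C)cc2)c2ccc(O[Si](C(C)C)(C(C)C)C(C)C)cc12 | intermediate
12 | 3-(2-methoxyethenyl)-1-(4-methylbenzenesulfonyl)-5-{[tri(propan-2-yl)silyl]oxy}-1H-indole (E/Z mixture) | COC=Cc1cn(S(=O)(=O)c2ccc(C)cc2)c2ccc(O[Si](C(C)C)(C(C)C)C(C)C)cc12 | intermediate
13 | 3-(1,2-dibromo-2-methoxyethyl)-1-(4-methylbenzenesulfonyl)-5-{[tri(propan-2-yl)silyl]oxy}-1H-indole (diastereomer mixture) | COC(Br)C(Br)c1cn(S(=O)(=O)c2ccc(C)cc2)c2ccc(O[Si](C(C)C)(C(C)C)C(C)C)cc12 | intermediate (not isolated)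
14 | 3-(1-bromo-2-methoxyethenyl)-1-(4-methylbenzenesulfonyl)-5-{[tri(propan-2-yl)silyl]oxy}-1H-indole (E/Z mixture) | COC=C(Br)c1cn(S(=O)(=O)c2ccc(C)cc2)c2ccc(O[Si](C(C)C)(C(C)C)C(C)C)cc12 | intermediate
15 | {2-methoxy-1-[1-(4-methylbenzenesulfonyl)-5-{[tri(propan-2-yl)silyl]oxy}-1H-indol-3-yl]ethenyl}lithium | COC=C([Li])c1cn(S(=O)(=O)c2ccc(C)cc2)c2ccc(O[Si](C(C)C)(C(C)C)C(C)C)cc12 | intermediate (not isolated)
16 | 4-hydroxy-3-methoxy-4-{2-methoxy-1-[1-(4-methylbenzenesulfonyl)-5-{[tri(propan-2-yl)silyl]oxy}-1H-indol-3-yl]ethenyl}-2-[6-(3-methylbut-2-en-1-yl)-1-(4-methylbenzenesulfonyl)-1H-indol-3-yl]cyclobut-2-en-1-one (racemic; E/Z mixture) | O=C1C(c2cn(S(=O)(=O)c3ccc(C)cc3)c3cc(CC=C(C)C)ccc23)=C(OC)C1(O)C(=COC)c1cn(S(=O)(=O)c2ccc(C)cc2)c2ccc(O[Si](C(C)C)(C(C)C)C(C)C)cc12 | intermediate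
17 | 4-hydroxy-3,6-dimethoxy-5-[1-(4-methylbenzenesulfonyl)-5-{[tri(propan-2-yl)silyl]oxy}-1H-indol-3-yl]-2-[6-(3-methylbut-2-en-1-yl)-1-(4-methylbenzenesulfonyl)-1H-indol-3-yl]hexa-1,3,5-trien-1-one | O=C=C(c1cn(S(=O)(=O)c2ccc(C)cc2)c2cc(CC=C(C)C)ccc12)C(OC)=C(O)C(=COC)c1cn(S(=O)(=O)c2ccc(C)cc2)c2ccc(O[Si](C(C)C)(C(C)C)C(C)C)cc12 | intermediate (not isolated)
18 | 3,6-dimethoxy-2-[6-(3-methylbut-2-en-1-yl)-1-(4-methylbenzenesulfonyl)-1H-indol-3-yl]-5-[1-(4-methylbenzenesulfonyl)-5-{[tri(propan-2-yl)silyl]oxy}-1H-indol-3-yl]benzene-1,4-diol | COc1c(O)c(-c2cn(S(=O)(=O)c3ccc(C)cc3)c3cc(CC=C(C)C)ccc23)c(OC)c(O)c1-c1cn(S(=O)(=O)c2ccc(C)cc2)c2ccc(O[Si](C(C)C)(C(C)C)C(C)C)cc12 | intermediate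
19 | 6-(3-methylbut-2-en-1-yl)-1-(4-methylbenzenesulfonyl)-3-{2,3,5,6-tetramethoxy-4-[1-(4-methylbenzenesulfonyl)-5-{[tri(propan-2-yl)silyl]oxy}-1H-indol-3-yl]phenyl}-1H-indole | COc1c(OC)c(-c2cn(S(=O)(=O)c3ccc(C)cc3)c3cc(CC=C(C)C)ccc23)c(OC)c(OC)c1-c1cn(S(=O)(=O)c2ccc(C)cc2)c2ccc(O[Si](C(C)C)(C(C)C)C(C)C)cc12 | intermediate
20 | 3-{2,3,5,6-tetramethoxy-4-[6-(3-methylbut-2-en-1-yl)-1H-indol-3-yl]phenyl}-1H-indol-5-ol | COc1c(OC)c(-c2c[nH]c3ccc(O)cc23)c(OC)c(OC)c1-c1c[nH]c2cc(CC=C(C)C)ccc12 | target

## Step count and risks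

Total: 11 steps. Longest linear sequence: 8 steps (steps 4, 5, 6, 7, 8, 9, 10, 11); the other branch is steps 1 to 3.

**Step 9 (key step).** Most likely to go wrong: the ketene is intercepted by the tertiary hydroxyl (lactonization to a butenolide) when closure against the inward methoxy group is slow; the free hydroquinone may also be lost by oxidation during the thermolysis. The fallback sets out from 14 and 8. The lithium alkoxide formed in step 8 is not protonated but O-methylated in the flask (MeOTf, −78 to 0 °C) to give the 4-methoxycyclobutenone methyl ether F1. At 110 °C this opens to the fully capped dienylketene F2, which has no hydroxyl to trap the ketene and can only electrocyclize, giving the air-stable trimethoxyphenol F3. Methylation of its single phenol (MeI, K2CO3, acetone) returns to the route at 19. Should the closure itself fail for steric reasons, the sequence given under step 8 closes a less substituted ring.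

**Step 8.** Most likely to go wrong: loss of lithium methoxide from the isomer of 15 in which lithium is anti to the methoxy group (β-elimination to the alkyne) before addition, and attack of tert-butyllithium on a sulfonamide. The fallback uses a vinyllithium without the β-methoxy group and adds the fourth oxygen afterwards. It sets out from 11 and 8.
- Wittig methylenation of 11 (Ph3PCH3Br, NaN(SiMe3)2) gives the 3-ethenylindole F4.
- Bromine addition gives dibromide F5, and DBU gives the 1-bromoethenylindole F6.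
- Bromine–lithium exchange gives the α-arylvinyllithium F7, which cannot eliminate and adds to 8 to give carbinol F8, an ordinary tertiary allylic alcohol.
- Thermolysis through dienylketene F9 gives the pentasubstituted hydroquinone F10.
- Oxidation with Ag2O gives quinone F11.
- Conjugate addition of methanol at its only free position (MeOH, Et3N, air) gives the dimethoxyquinone F12.
- Reduction with Na2S2O4 returns to the route at 18.

**Step 7.** Most likely to go wrong: loss of HBr in the wrong sense, or substitution of the anomeric bromide of 13 by the amine base. The fallback sets out from 12. NBS in methanol adds bromine and methanol across the enol ether to give the stable bromoacetal F13. Elimination of methanol from the acetal (TMSOTf, i-Pr2NEt, CH2Cl2), which can only remove the hydrogen on the bromine-bearing carbon, returns to the route at 14.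

**Step 11.** Most likely to go wrong: incomplete N–S cleavage by fluoride, or oxidative degradation of the 5-hydroxyindolate under hot basic fluoride. The fallback sets out from 19 and splits the deprotection. TBAF at 0 °C removes only the silyl ether to give the bis-sulfonamide phenol F14. Reductive N–S cleavage by electron transfer (Mg, MeOH, rt) then frees both indoles without affecting the isolated prenyl alkene, and returns to the route at 20.

## Further compounds

F1 | step 9 | 3,4-dimethoxy-4-{2-methoxy-1-[1-(4-methylbenzenesulfonyl)-5-{[tri(propan-2-yl)silyl]oxy}-1H-indol-3-yl]ethenyl}-2-[6-(3-methylbut-2-en-1-yl)-1-(4-methylbenzenesulfonyl)-1H-indol-3-yl]cyclobut-2-en-1-one | O=C1C(c2cn(S(=O)(=O)c3ccc(C)cc3)c3cc(CC=C(C)C)ccc23)=C(OC)C1(OC)C(=COC)c1cn(S(=O)(=O)c2ccc(C)cc2)c2ccc(O[Si](C(C)C)(C(C)C)C(C)C)cc12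
F2 | step 9 | 3,4,6-trimethoxy-5-[1-(4-methylbenzenesulfonyl)-5-{[tri(propan-2-yl)silyl]oxy}-1H-indol-3-yl]-2-[6-(3-methylbut-2-en-1-yl)-1-(4-methylbenzenesulfonyl)-1H-indol-3-yl]hexa-1,3,5-trien-1-one | O=C=C(c1cn(S(=O)(=O)c2ccc(C)cc2)c2cc(CC=C(C)C)ccc12)C(OC)=C(OC)C(=COC)c1cn(S(=O)(=O)c2ccc(C)cc2)c2ccc(O[Si](C(C)C)(C(C)C)C(C)C)cc12
F3 | step 9 | 3,4,6-trimethoxy-2-[6-(3-methylbut-2-en-1-yl)-1-(4-methylbenzenesulfonyl)-1H-indol-3-yl]-5-[1-(4-methylbenzenesulfonyl)-5-{[tri(propan-2-yl)silyl]oxy}-1H-indol-3-yl]phenol | COc1c(O)c(-c2cn(S(=O)(=O)c3ccc(C)cc3)c3cc(CC=C(C)C)ccc23)c(OC)c(OC)c1-c1cn(S(=O)(=O)c2ccc(C)cc2)c2ccc(O[Si](C(C)C)(C(C)C)C(C)C)cc12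
F4 | step 8 | 3-ethenyl-1-(4-methylbenzenesulfonyl)-5-{[tri(propan-2-yl)silyl]oxy}-1H-indole | C=Cc1cn(S(=O)(=O)c2ccc(C)cc2)c2ccc(O[Si](C(C)C)(C(C)C)C(C)C)cc12
F5 | step 8 | 3-(1,2-dibromoethyl)-1-(4-methylbenzenesulfonyl)-5-{[tri(propan-2-yl)silyl]oxy}-1H-indole (racemic) | BrCC(Br)c1cn(S(=O)(=O)c2ccc(C)cc2)c2ccc(O[Si](C(C)C)(C(C)C)C(C)C)cc12
F6 | step 8 | 3-(1-bromoethenyl)-1-(4-methylbenzenesulfonyl)-5-{[tri(propan-2-yl)silyl]oxy}-1H-indole | C=C(Br)c1cn(S(=O)(=O)c2ccc(C)cc2)c2ccc(O[Si](C(C)C)(C(C)C)C(C)C)cc12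
F7 | step 8 | {1-[1-(4-methylbenzenesulfonyl)-5-{[tri(propan-2-yl)silyl]oxy}-1H-indol-3-yl]ethenyl}lithium | C=C([Li])c1cn(S(=O)(=O)c2ccc(C)cc2)c2ccc(O[Si](C(C)C)(C(C)C)C(C)C)cc12
F8 | step 8 | 4-hydroxy-3-methoxy-4-{1-[1-(4-methylbenzenesulfonyl)-5-{[tri(propan-2-yl)silyl]oxy}-1H-indol-3-yl]ethenyl}-2-[6-(3-methylbut-2-en-1-yl)-1-(4-methylbenzenesulfonyl)-1H-indol-3-yl]cyclobut-2-en-1-one (racemic) | O=C1C(c2cn(S(=O)(=O)c3ccc(C)cc3)c3cc(CC=C(C)C)ccc23)=C(OC)C1(O)C(=C)c1cn(S(=O)(=O)c2ccc(C)cc2)c2ccc(O[Si](C(C)C)(C(C)C)C(C)C)cc12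
F9 | step 8 | 4-hydroxy-3-methoxy-5-[1-(4-methylbenzenesulfonyl)-5-{[tri(propan-2-yl)silyl]oxy}-1H-indol-3-yl]-2-[6-(3-methylbut-2-en-1-yl)-1-(4-methylbenzenesulfonyl)-1H-indol-3-yl]hexa-1,3,5-trien-1-one | O=C=C(c1cn(S(=O)(=O)c2ccc(C)cc2)c2cc(CC=C(C)C)ccc12)C(OC)=C(O)C(=C)c1cn(S(=O)(=O)c2ccc(C)cc2)c2ccc(O[Si](C(C)C)(C(C)C)C(C)C)cc12
F10 | step 8 | 3-methoxy-2-[6-(3-methylbut-2-en-1-yl)-1-(4-methylbenzenesulfonyl)-1H-indol-3-yl]-5-[1-(4-methylbenzenesulfonyl)-5-{[tri(propan-2-yl)silyl]oxy}-1H-indol-3-yl]benzene-1,4-diol | COc1c(O)c(-c2cn(S(=O)(=O)c3ccc(C)cc3)c3ccc(O[Si](C(C)C)(C(C)C)C(C)C)cc23)cc(O)c1-c1cn(S(=O)(=O)c2ccc(C)cc2)c2cc(CC=C(C)C)ccc12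
F11 | step 8 | 3-methoxy-2-[6-(3-methylbut-2-en-1-yl)-1-(4-methylbenzenesulfonyl)-1H-indol-3-yl]-5-[1-(4-methylbenzenesulfonyl)-5-{[tri(propan-2-yl)silyl]oxy}-1H-indol-3-yl]cyclohexa-2,5-diene-1,4-dione | COC1=C(c2cn(S(=O)(=O)c3ccc(C)cc3)c3cc(CC=C(C)C)ccc23)C(=O)C=C(c2cn(S(=O)(=O)c3ccc(C)cc3)c3ccc(O[Si](C(C)C)(C(C)C)C(C)C)cc23)C1=O
F12 | step 8 | 3,6-dimethoxy-2-[6-(3-methylbut-2-en-1-yl)-1-(4-methylbenzenesulfonyl)-1H-indol-3-yl]-5-[1-(4-methylbenzenesulfonyl)-5-{[tri(propan-2-yl)silyl]oxy}-1H-indol-3-yl]cyclohexa-2,5-diene-1,4-dione | COC1=C(c2cn(S(=O)(=O)c3ccc(C)cc3)c3cc(CC=C(C)C)ccc23)C(=O)C(OC)=C(c2cn(S(=O)(=O)c3ccc(C)cc3)c3ccc(O[Si](C(C)C)(C(C)C)C(C)C)cc23)C1=O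
F13 | step 7 | 3-(1-bromo-2,2-dimethoxyethyl)-1-(4-methylbenzenesulfonyl)-5-{[tri(propan-2-yl)silyl]oxy}-1H-indole (racemic) | COC(OC)C(Br)c1cn(S(=O)(=O)c2ccc(C)cc2)c2ccc(O[Si](C(C)C)(C(C)C)C(C)C)cc12
F14 | step 11 | 1-(4-methylbenzenesulfonyl)-3-{2,3,5,6-tetramethoxy-4-[6-(3-methylbut-2-en-1-yl)-1-(4-methylbenzenesulfonyl)-1H-indol-3-yl]phenyl}-1H-indol-5-ol | COc1c(OC)c(-c2cn(S(=O)(=O)c3ccc(C)cc3)c3cc(CC=C(C)C)ccc23)c(OC)c(OC)c1-c1cn(S(=O)(=O)c2ccc(C)cc2)c2ccc(O)cc12
A1 | alternative 1 | 1,4-dibromo-2,3,5,6-tetramethoxybenzene | COc1c(OC)c(Br)c(OC)c(OC)c1Br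
A2 | alternative 1 | 6-(3-methylbut-2-en-1-yl)-1-(4-methylbenzenesulfonyl)-3-(4,4,5,5-tetramethyl-1,3,2-dioxaborolan-2-yl)-1H-indole | CC(C)=CCc1ccc2c(B3OC(C)(C)C(C)(C)O3)cn(S(=O)(=O)c3ccc(C)cc3)c2c1
A3 | alternative 1 | 3-(4-bromo-2,3,5,6-tetramethoxyphenyl)-6-(3-methylbut-2-en-1-yl)-1-(4-methylbenzenesulfonyl)-1H-indole | COc1c(OC)c(Br)c(OC)c(OC)c1-c1cn(S(=O)(=O)c2ccc(C)cc2)c2cc(CC=C(C)C)ccc12
A4 | alternative 1 | 1-(4-methylbenzenesulfonyl)-3-(4,4,5,5-tetramethyl-1,3,2-dioxaborolan-2-yl)-5-{[tri(propan-2-yl)silyl]oxy}-1H-indole | CC(C)[Si](Oc1ccc2c(c1)c(B1OC(C)(C)C(C)(C)O1)cn2S(=O)(=O)c1ccc(C)cc1)(C(C)C)C(C)C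
A5 | alternative 1 | 2,5-dichlorocyclohexa-2,5-diene-1,4-dione | O=C1C=C(Cl)C(=O)C=C1Cl
A6 | alternative 2 | methyl 3-[6-(3-methylbut-2-en-1-yl)-1H-indol-3-yl]-2-oxopropanoate | COC(=O)C(=O)Cc1c[nH]c2cc(CC=C(C)C)ccc12
A7 | alternative 2 | methyl 2-oxo-3-(5-{[tri(propan-2-yl)silyl]oxy}-1H-indol-3-yl)propanoate | COC(=O)C(=O)Cc1c[nH]c2ccc(O[Si](C(C)C)(C(C)C)C(C)C)cc12
A8 | alternative 2 | 2,5-dihydroxy-3-[6-(3-methylbut-2-en-1-yl)-1H-indol-3-yl]-6-(5-{[tri(propan-2-yl)silyl]oxy}-1H-indol-3-yl)cyclohexa-2,5-diene-1,4-dione | O=C1C(O)=C(c2c[nH]c3cc(CC=C(C)C)ccc23)C(=O)C(O)=C1c1c[nH]c2ccc(O[Si](C(C)C)(C(C)C)C(C)C)cc12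
A9 | alternative 3 | pentacarbonyl{methoxy[1-methoxy-2-(1-(4-methylbenzenesulfonyl)-5-{[tri(propan-2-yl)silyl]oxy}-1H-indol-3-yl)ethenyl]methylidene}chromium | COC(C(OC)=Cc1cn(S(=O)(=O)c2ccc(C)cc2)c2ccc(O[Si](C(C)C)(C(C)C)C(C)C)cc12)=[Cr](=C=O)(=C=O)(=C=O)(=C=O)=C=O
A10 | alternative 3 | 3-(methoxyethynyl)-6-(3-methylbut-2-en-1-yl)-1-(4-methylbenzenesulfonyl)-1H-indole | COC#Cc1cn(S(=O)(=O)c2ccc(C)cc2)c2cc(CC=C(C)C)ccc12
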